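I start from the last reading of the earlier runs, 20.0 d, after each dose is in, and ask what the next flask's best target will be.

the same everywhere: catalyst 3.7 mM
- birch: starting material 0.17 M (fed, over 4.0 d); protic impurity 0.068 M; run made earlier; the fed solution adds 0.10 times the starting volume
- maple: starting material 0.68 M (fed, over 4.0 d); protic impurity 0.068 M; run made earlier; the fed solution adds 0.10 times the starting volume
- larch: starting material 0.34 M (fed, over 4.0 d); protic impurity 0.14 M; run made earlier; the fed solution adds 0.10 times the starting volume
- flask: starting material 0.34 M (fed, over 4.0 d); protic impurity 0.0680 M; the fed solution adds 0.10 times the starting volume; time 15 d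

| birch: time / d | birch: target / % | maple: time / d | maple: target / % | larch: time / d | larch: target / % |
|---|---|---|---|---|---|
| 1.04 | 8 | 1.04 | 9 | 1.04 | 5 |
| 3.00 | 18 | 3.00 | 19 | 3.00 | 13 |
| 8.00 | 24 | 8.00 | 29 | 8.00 | 19 |
| 20.0 | 22 | 20.0 | 34 | 20.0 | 23 |

(each reading ± 2 percentage points)

1. when, up to 15 d, the flask holds most target
2. the amount of target, in percent of the starting material charged, at that time

- every charge counts on the volume at the start, and the solution that is fed holds the whole dose
- the numbers in the tables scatter by 2 percentage points (one standard deviation)
- percentages count the whole charge, also what has not yet gone in

I suppose that each molecule of protic impurity destroys one molecule of starting material, with the impurity as limiting reagent of that loss. That leaves the spendable share, one minus impurity over whole charge, and for the flask it is 80.0%. I then freeze the target per spendable share. Maple, which shares the flask's impurity, reads 37.8%, and larch, which shares its charge, reads 39.1%.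

These give two ways to the flask's best target: 30.2% from maple and 31.3% from larch. They rest on different readings and agree within a scatter of 2 percentage points, so I commit to 30.8%.

The date stays open. From 8.00 d to 20.0 d birch falls 2 points, while maple rises 5 points and larch 4 points, and the spendable share carries no clock.

The forecast says 28% at 15 d, a level below mine: “Interpolating at 15 d between about 23% and 33% gives about 28%.”

The flask holds most target at 4.35 d, namely 30.0%.

    starting material + catalyst ⇌ target + catalyst, rate k1*[starting material]*[catalyst] forward; the back reaction follows from the equilibrium constant (K = 0.840, k = 0.480 M⁻¹ min⁻¹)
    target ⇌ isomer of the product (K = 0.700, k = 6.10 × 10⁻⁵ min⁻¹)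
    starting material + protic impurity → quenched substrate (k = 0.0220 M⁻¹ min⁻¹)
    isomer of the product + catalyst ⇌ starting material + catalyst, rate k4*[catalyst]*[isomer of the product] forward; the back reaction follows from the equilibrium constant (k = 0.0820 M⁻¹ min⁻¹)

In the flask at 15.0 d, starting material goes into target with a half-life of 0.30 d by that forward rate alone, shorter than the 1.10 d relaxation half-life of isomer of the product and starting material by their step alone. Target reads 30.0% at 4.35 d and 28.0% at 7.50 d, while the isomer of the product climbs from 13.9% to 18.7%. Quenched substrate in the flask stands at 20.0% at 15.0 d, with protic impurity at 0%, and that is the part the spendable share of 80.0% leaves out. The neighbour flask with 0.12 M of protic impurity has a spendable share of 64.7% and ends with 35.3% quenched substrate; its share reckons 24.9% of target against a simulated best of 24.4%.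

The data stem from a simulated flask from invented constants; the scatter is artificial.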